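**Retrosynthetic overview**
1. Enone Cα=Cβ: Claisen–Schmidt disconnection into the ring A methyl ketone (2,4-dihydroxy-3-prenylacetophenone, from resacetophenone and prenyl bromide) and the ring B aldehyde that already carries the complete side chain.
2. Isopropenyl carbinol: retro-dehydration to the (R)-2,3-dihydroxy-3-methylbutyl arene, so the C–O stereocenter is never part of a bond-making or bond-breaking event.
3. Key aryl–CH2 bond: visible-light nickel/photoredox reductive coupling of 4-hydroxy-3-iodobenzaldehyde with the CH2 terminus of an enantiopure epoxy tertiary alcohol.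
4. The epoxy alcohol comes from serine-derived methyl (R)-glycidate by addition of two methyl groups; its C2 is the only stereocenter of the target and is bought.
5. No ring is formed: both benzene rings are purchased and the oxirane is only opened.

Assumption: methyl (R)-glycidate, 4-hydroxy-3-iodobenzaldehyde, 2,4-dihydroxyacetophenone and prenyl bromide are taken as catalogue chemicals.

**Step 1**
Reactants: 1 methyl (2R)-oxirane-2-carboxylate (methyl (R)-glycidate)
Product: 2 (R)-2-(oxiran-2-yl)propan-2-ol
Conditions: MeMgBr (2.2 equiv), THF, −78 → −30 °C; then sat. aq. NH4Cl at −30 °C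
Reagents that add atoms: methylmagnesium bromide, C[Mg]Br
Why: Double Grignard addition to the ester is faster than epoxide opening at low temperature and gives the tertiary carbinol, and since no bond to C2 is made or broken the bought stereocenter stays (R).

**Step 2**
Reactants: 2 (R)-2-(oxiran-2-yl)propan-2-ol; 3 aryl iodide 4-hydroxy-3-iodobenzaldehyde
Product: 5 diol aldehyde 3-[(2R)-2,3-dihydroxy-3-methylbutyl]-4-hydroxybenzaldehyde, via iodohydrin 4 (not isolated)
Conditions: 2 (1.5 equiv), 2,4,5,6-tetra(9H-carbazol-9-yl)isophthalonitrile (4CzIPN, 2 mol %), NiBr2·DME (10 mol %), 4,4'-di-tert-butyl-2,2'-bipyridine (12 mol %), NaI (25 mol %), Et3N (3.5 equiv), DMA, blue LEDs (450 nm), 25 °C, N2, 24 h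
Reagents that add atoms: none
Why: Proposed new method: an iodide-relay nickel/photoredox cross-electrophile coupling of an unprotected ortho-iodophenol with an enantiopure epoxy tertiary alcohol, in which triethylammonium iodide (from NaI, Et3N and the acidic phenol) opens epoxide 2 by SN2 at its unsubstituted CH2 to iodohydrin 4 without touching the C–O bond of the stereocenter, photoexcited 4CzIPN is quenched by Et3N and its radical anion reduces divalent nickel to zerovalent nickel, which inserts into the aryl–I bond of 3, the α-aminoalkyl radical derived from Et3N abstracts iodine from 4 to give a primary β-hydroxyalkyl radical that is captured at nickel, and reductive elimination from trivalent nickel forms the aryl–CH2 bond with the (R) center retained while iodide returns to the relay; the closest known reaction types are the nickel/photoredox reductive coupling of aryl iodides with simple epoxides and the thermal nickel/iodide reductive arylation of terminal epoxides at the less hindered carbon, neither of which has been shown for glycidate-derived epoxy alcohols with a free carbinol or for free halophenols.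

**Step 3**
Reactants: 5 diol aldehyde 3-[(2R)-2,3-dihydroxy-3-methylbutyl]-4-hydroxybenzaldehyde
Product: 7 allylic diacetate 2-[(2R)-2-(acetyloxy)-3-methylbut-3-en-1-yl]-4-formylphenyl acetate, via hydroxy diacetate 6 (not isolated)
Conditions: Ac2O (2.3 equiv), pyridine, 4-(dimethylamino)pyridine (5 mol %), CH2Cl2, 25 °C; evaporate; then SOCl2 (2.5 equiv), pyridine, CH2Cl2, −10 → 0 °C
Reagents that add atoms: acetic anhydride, CC(=O)OC(C)=O
Why: O-Acetylation caps the phenol and the secondary alcohol but not the tertiary one, whose chlorosulfite then undergoes pyridine-induced E2 dehydration toward a methyl group because the only other β-hydrogen sits on the hindered, acetoxy-deactivated C2, so the isopropenyl group forms and the stereocenter, not involved, stays (R).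

**Step 4**
Reactants: 8 ketone 1-(2,4-dihydroxyphenyl)ethan-1-one (2,4-dihydroxyacetophenone); 9 prenyl bromide (1-bromo-3-methylbut-2-ene)
Product: 10 prenyl ketone 1-[2,4-dihydroxy-3-(3-methylbut-2-en-1-yl)phenyl]ethan-1-one
Conditions: KOH (10% aq., 2.2 equiv), 9 (1.1 equiv), 0 → 25 °C; then dil. HCl; chromatography
Reagents that add atoms: none
Why: C-Alkylation of the ambident resorcinol-type phenolate in water (SN2 on the allylic bromide) goes mainly to C3 between the two oxygens, and the 5-prenyl and O-prenyl isomers are removed by chromatography (about 30% expected).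

**Step 5**
Reactants: 7 allylic diacetate 2-[(2R)-2-(acetyloxy)-3-methylbut-3-en-1-yl]-4-formylphenyl acetate; 10 prenyl ketone 1-[2,4-dihydroxy-3-(3-methylbut-2-en-1-yl)phenyl]ethan-1-one
Product: 12 target chalcone (2E)-1-[2,4-dihydroxy-3-(3-methylbut-2-en-1-yl)phenyl]-3-{4-hydroxy-3-[(2R)-2-hydroxy-3-methylbut-3-en-1-yl]phenyl}prop-2-en-1-one, via hydroxy aldehyde 11 (not isolated)
Conditions: 7 (1.1 equiv), KOH (50% aq., 20 equiv), EtOH, 0 → 40 °C, 48 h; then 1 M HCl to pH 5 at 0 °C
Reagents that add atoms: none
Why: Aqueous KOH first saponifies both acetates to 11 and then drives the Claisen–Schmidt (crossed aldol) condensation of the methyl ketone enolate with the non-enolisable aldehyde, E1cB loss of water giving the thermodynamically favoured E enone while the carbinol stereocenter is untouched by base.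

**Compound list**
1 | methyl (2R)-oxirane-2-carboxylate | COC(=O)[C@H]1CO1 | starting material
2 | (R)-2-(oxiran-2-yl)propan-2-ol | CC(C)(O)[C@H]1CO1 | intermediate
3 | 4-hydroxy-3-iodobenzaldehyde | O=Cc1ccc(O)c(I)c1 | starting material
4 | (3S)-4-iodo-2-methylbutane-2,3-diol | CC(C)(O)[C@H](O)CI | intermediate
5 | 3-[(2R)-2,3-dihydroxy-3-methylbutyl]-4-hydroxybenzaldehyde | CC(C)(O)[C@H](O)Cc1cc(C=O)ccc1O | intermediate
6 | 2-[(2R)-2-(acetyloxy)-3-hydroxy-3-methylbutyl]-4-formylphenyl acetate | CC(C)(O)[C@H](OC(C)=O)Cc1cc(C=O)ccc1OC(C)=O | intermediate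
7 | 2-[(2R)-2-(acetyloxy)-3-methylbut-3-en-1-yl]-4-formylphenyl acetate | C=C(C)[C@H](OC(C)=O)Cc1cc(C=O)ccc1OC(C)=O | intermediate
8 | 1-(2,4-dihydroxyphenyl)ethan-1-one | CC(=O)c1ccc(O)cc1O | starting material
9 | 1-bromo-3-methylbut-2-ene | CC(C)=CCBr | starting material
10 | 1-[2,4-dihydroxy-3-(3-methylbut-2-en-1-yl)phenyl]ethan-1-one | CC(=O)c1ccc(O)c(CC=C(C)C)c1O | intermediate
11 | 4-hydroxy-3-[(2R)-2-hydroxy-3-methylbut-3-en-1-yl]benzaldehyde | C=C(C)[C@H](O)Cc1cc(C=O)ccc1O | intermediate
12 | (2E)-1-[2,4-dihydroxy-3-(3-methylbut-2-en-1-yl)phenyl]-3-{4-hydroxy-3-[(2R)-2-hydroxy-3-methylbut-3-en-1-yl]phenyl}prop-2-en-1-one | C=C(C)[C@H](O)Cc1cc(/C=C/C(=O)c2ccc(O)c(CC=C(C)C)c2O)ccc1O | target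

**Step count and risks**
Total step count: 5. Longest linear sequence: 4 steps (steps 1, 2, 3 and 5, from 1 to 12); step 4 supplies the second fragment.

The three steps most likely to fail:

Step 2, the new photochemical coupling. The phenoxide of 3 may quench the excited photocatalyst, nickel may give O-arylation or hydrodeiodination of 3, and iodide opening of 2 may be slow. The fallback uses known chemistry, a polar copper-catalysed epoxide opening in place of the radical coupling; it sets out from 3 (with 2) and comes back at 5. The aldehyde of 3 is masked with ethylene glycol (TsOH, toluene, azeotropic water removal) as 4-(1,3-dioxolan-2-yl)-2-iodophenol F1. MeMgCl (1 equiv) and then iPrMgCl·LiCl (THF, −20 °C, iodine–magnesium exchange) turn it into the arylmagnesium reagent chloro[2-(chloromagnesiooxy)-5-(1,3-dioxolan-2-yl)phenyl]magnesium F2. With CuI (10 mol %) this opens epoxide 2 (one extra equivalent of MeMgCl for its hydroxyl) at the CH2 terminus by SN2, again without touching the stereocenter, to give 2-[(2R)-2,3-dihydroxy-3-methylbutyl]-4-(1,3-dioxolan-2-yl)phenol F3. 1 M HCl in THF removes the acetal and returns 5.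

Step 4, the direct C-prenylation. It gives 10 only as the main component of a mixture with 5-prenyl, O-prenyl and bis-prenyl isomers. The fallback replaces intermolecular C-alkylation by an O-alkylation and sigmatropic transfer; it sets out from 8 and comes back at 10. Selective 4-O-alkylation of 8 with 3-chloro-3-methylbut-1-yne (K2CO3, KI, acetone, reflux; the chelated 2-OH stays free) gives 1-[2-hydroxy-4-(2-methylbut-3-yn-2-yloxy)phenyl]ethan-1-one F4. Semihydrogenation (H2, Pd/CaCO3–Pb(OAc)2, quinoline, EtOAc) gives 1-[2-hydroxy-4-(2-methylbut-3-en-2-yloxy)phenyl]ethan-1-one F5. Heating (N,N-diethylaniline, 180 °C) brings about the aromatic Claisen rearrangement, which delivers the prenyl group to C3 between the two oxygens and returns 10.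

Step 5, the condensation of two unprotected polyphenolates. It is slow, conversion may stay incomplete, and the 2'-hydroxychalcone can close to the flavanone on acidification. The fallback uses protected partners; it sets out from 7 and 10 and comes back at 12. Methanolysis of 7 (K2CO3, MeOH, 0 °C) gives 11, now isolated, whose phenol is capped (MOMCl, K2CO3, acetone) as 3-[(2R)-2-hydroxy-3-methylbut-3-en-1-yl]-4-(methoxymethoxy)benzaldehyde F6. Ketone 10 is capped in the same way at its non-chelated 4-OH as 1-[2-hydroxy-4-(methoxymethoxy)-3-(3-methylbut-2-en-1-yl)phenyl]ethan-1-one F7. The Claisen–Schmidt condensation of F6 and F7 (KOH, EtOH–H2O, 25 °C) then involves only the chelated phenolate and gives (2E)-1-[2-hydroxy-4-(methoxymethoxy)-3-(3-methylbut-2-en-1-yl)phenyl]-3-{3-[(2R)-2-hydroxy-3-methylbut-3-en-1-yl]-4-(methoxymethoxy)phenyl}prop-2-en-1-one F8. Dilute HCl in MeOH (40 °C) removes both methoxymethyl groups and returns 12.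

**Further compounds**
F1 | step 2 | 4-(1,3-dioxolan-2-yl)-2-iodophenol | Oc1ccc(C2OCCO2)cc1I
F2 | step 2 | chloro[2-(chloromagnesiooxy)-5-(1,3-dioxolan-2-yl)phenyl]magnesium | Cl[Mg]Oc1ccc(C2OCCO2)cc1[Mg]Cl
F3 | step 2 | 2-[(2R)-2,3-dihydroxy-3-methylbutyl]-4-(1,3-dioxolan-2-yl)phenol | CC(C)(O)[C@H](O)Cc1cc(C2OCCO2)ccc1O
F4 | step 4 | 1-[2-hydroxy-4-(2-methylbut-3-yn-2-yloxy)phenyl]ethan-1-one | CC(=O)c1ccc(OC(C)(C)C#C)cc1O
F5 | step 4 | 1-[2-hydroxy-4-(2-methylbut-3-en-2-yloxy)phenyl]ethan-1-one | CC(=O)c1ccc(OC(C)(C)C=C)cc1O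
F6 | step 5 | 3-[(2R)-2-hydroxy-3-methylbut-3-en-1-yl]-4-(methoxymethoxy)benzaldehyde | C=C(C)[C@H](O)Cc1cc(C=O)ccc1OCOC
F7 | step 5 | 1-[2-hydroxy-4-(methoxymethoxy)-3-(3-methylbut-2-en-1-yl)phenyl]ethan-1-one | CC(=O)c1ccc(OCOC)c(CC=C(C)C)c1O
F8 | step 5 | (2E)-1-[2-hydroxy-4-(methoxymethoxy)-3-(3-methylbut-2-en-1-yl)phenyl]-3-{3-[(2R)-2-hydroxy-3-methylbut-3-en-1-yl]-4-(methoxymethoxy)phenyl}prop-2-en-1-one | C=C(C)[C@H](O)Cc1cc(/C=C/C(=O)c2ccc(OCOC)c(CC=C(C)C)c2O)ccc1OCOC
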